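**Assumption:** the stereocentre in the SMILES is C2 of the flavan and is (S). 7-Hydroxychromone, 3-chloro-3-methylbut-1-yne and the catalysts and ligands are taken as commercial.

## Retrosynthetic overview
1. The last bond made is C2'–prenyl, by aromatic Claisen rearrangement of the 3'-O-(1,1-dimethylallyl) ether. That ether is the only protection the 3'-OH ever carries.
2. The C4 methylene comes from the flavanone by NaBH4 reduction, then a fluoride-triggered p-quinone-methide/borohydride deoxygenation. This also frees 7-OH and uses no acid.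
3. The key disconnection is C2–C1', not the chalcone or C2–O bond. A Rh-catalysed asymmetric 1,4-addition of the B/D-ring boronate to an intact 7-silyloxychromone sets (2S).
4. The boronate comes from sterically controlled Ir C–H borylation of 2,2-dimethylchromen-8-ol, which is made from catechol and a tertiary propargyl chloride.
5. Ring order: the dimethylpyran (D) ring is the only ring built (Step 2). Rings A/C are bought as the chromone and ring B is catechol.

## Route

**Step 1**
Reactants: 1 catechol; 2 3-chloro-3-methylbut-1-yne
Product: 3, 2-[(2-methylbut-3-yn-2-yl)oxy]phenol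
Conditions: 1 (3 equiv), 2 (1 equiv), DBU (1.3 equiv), CuCl2·2H2O (1 mol %), MeCN, 0 °C to rt, N2
Reagents that add atoms: 3-chloro-3-methylbut-1-yne (2), C#CC(C)(C)Cl
Why: Cu-catalysed O-propargylation of a phenoxide with a tertiary propargylic chloride; catechol is symmetric, so there is no regiochemical issue, and excess catechol suppresses dialkylation.

**Step 2**
Reactants: 3
Product: 4, 2,2-dimethyl-2H-chromen-8-ol
Conditions: PhNEt2, 185 °C, 2 h, N2
Reagents that add atoms: none
Why: Aryl propargyl ether Claisen rearrangement, [1,5]-H shift and oxa-6π electrocyclisation in cascade; only one ortho carbon is free, so only one chromene can form.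

**Step 3**
Reactants: 4
Product: 5, 2,2-dimethyl-6-(4,4,5,5-tetramethyl-1,3,2-dioxaborolan-2-yl)-2H-chromen-8-ol
Conditions: HBpin (1.1 equiv), rt (–H2); then B2pin2 (0.8 equiv), [Ir(OMe)(cod)]2 (1.5 mol %), dtbpy (3 mol %), THF, 65 °C; MeOH quench
Reagents that add atoms: B2pin2, CC1(C)OB(OC1(C)C)B1OC(C)(C)C(C)(C)O1; HBpin, CC1(C)OBOC1(C)C (it also forms a transient O–Bpin that MeOH removes)
Why: Sterically governed Ir-catalysed aromatic C–H borylation with the phenol masked in situ as ArOBpin; C6–H is the only C–H with no ortho substituent, because C5 is next to the vinyl-bearing C4a, C7 is next to OBpin, and the vinylic C–H bonds are blocked by CMe2 and the peri position.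

**Step 4**
Reactants: 6 2-methylbut-3-en-2-ol
Product: 7, tert-butyl (2-methylbut-3-en-2-yl) carbonate
Conditions: n-BuLi, THF, –78 °C; Boc2O, to rt
Reagents that add atoms: Boc2O, CC(C)(C)OC(=O)OC(=O)OC(C)(C)C
Why: O-acylation of a tertiary lithium alkoxide gives the ionisable allylic carbonate.

**Step 5**
Reactants: 5; 7
Product: 8, 2-{2,2-dimethyl-8-[(2-methylbut-3-en-2-yl)oxy]-2H-chromen-6-yl}-4,4,5,5-tetramethyl-1,3,2-dioxaborolane
Conditions: 7 (1.2 equiv), Pd(PPh3)4 (5 mol %), THF, 0–5 °C, stopped at full conversion
Reagents that add atoms: carbonate 7, C=CC(C)(C)OC(=O)OC(C)(C)C (delivers C5H9)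
Why: Tsuji–Trost O-allylation ("reverse prenylation"), in which the phenoxide attacks the more substituted terminus of the 1,1-dimethyl-π-allyl-Pd under kinetic control; low temperature, no added base and near-stoichiometric carbonate prevent branched-to-linear equilibration and allyl–aryl Suzuki coupling at Bpin.

**Step 6**
Reactants: 9 7-hydroxy-4H-chromen-4-one
Product: 10, 7-[(triisopropylsilyl)oxy]-4H-chromen-4-one
Conditions: TIPSCl, imidazole, DMF, rt
Reagents that add atoms: TIPSCl, CC(C)[Si](Cl)(C(C)C)C(C)C
Why: Phenol silylation; it stops formation of the unreactive vinylogous carboxylate, and the bulky TIPS group survives the aqueous Rh step.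

**Step 7 (key step)**
Reactants: 8; 10 (1.3 equiv)
Product: 11, (2S)-2-{2,2-dimethyl-8-[(2-methylbut-3-en-2-yl)oxy]-2H-chromen-6-yl}-7-[(triisopropylsilyl)oxy]-2,3-dihydro-4H-chromen-4-one
Conditions: [RhCl(C2H4)2]2 (2.5 mol %), (S)-MeO-F12-BIPHEP (5.5 mol %), aq KOH (10 mol %), dioxane/H2O 10:1, 45–50 °C
Reagents that add atoms: none beyond 8 and 10 (water supplies only H)
Why: Hayashi–Miyaura Rh(I)-catalysed asymmetric 1,4-addition, in which the aryl–Rh held by the electron-poor (S)-biaryl diphosphine inserts the chromone C2=C3 bond through the C2 Re face (the same quadrant model by which (S)-BINAP gives (S)-3-arylcyclohexanones) and hydrolysis of the oxa-π-allyl-Rh releases the (2S)-flavanone; the boronate has no ortho substituent (which is why prenylation is deferred), base is only catalytic so retro-oxa-Michael racemisation is avoided, and unactivated alkenes do not insert into aryl–Rh.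

**Step 8**
Reactants: 11
Product: 12, (2S,4S)-2-{2,2-dimethyl-8-[(2-methylbut-3-en-2-yl)oxy]-2H-chromen-6-yl}-7-[(triisopropylsilyl)oxy]-3,4-dihydro-2H-chromen-4-ol (2,4-cis)
Conditions: NaBH4, THF/MeOH 4:1, –10 to 0 °C; crude product used directly
Reagents that add atoms: none
Why: Borohydride 1,2-reduction with axial hydride delivery gives the 2,4-cis alcohol; the C4 configuration does not matter because it is erased in Step 9, and fast cold reduction outruns base-induced ring opening so C2 stays S.

**Step 9**
Reactants: 12
Product: 13, (2S)-2-{2,2-dimethyl-8-[(2-methylbut-3-en-2-yl)oxy]-2H-chromen-6-yl}-3,4-dihydro-2H-chromen-7-ol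
Conditions: TBAF (1.2 equiv), NaBH4 (8 equiv), THF/i-PrOH 1:1, 0 to 65 °C; aq NH4Cl
Reagents that add atoms: none
Why: Proposed new method: fluoride unmasks the 7-phenoxide, which is para to C4 and expels the C4 hydroxide/borate to give a p-quinone methide further stabilised by O1, and borohydride adds 1,6 at C4 faster than the methide can tautomerise to the flav-3-ene, so CH2 and free 7-OH arise in one acid-free operation that leaves C2, the tertiary allyl aryl ether and the chromene untouched; the closest known reaction types are NaBH4 hydrogenolysis of p-hydroxybenzyl alcohols and p-hydroxyaryl ketones via quinone methides, and fluoride-triggered quinone methide generation from O-silyl hydroxybenzyl derivatives.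

**Step 10**
Reactants: 13
Product: 14, kazinol B, (2S)-2-[8-hydroxy-2,2-dimethyl-7-(3-methylbut-2-en-1-yl)-2H-chromen-6-yl]-3,4-dihydro-2H-chromen-7-ol
Conditions: degassed DMF, 120 °C, 2–3 h, Ar
Reagents that add atoms: none
Why: Aromatic Claisen [3,3] rearrangement of the 1,1-dimethylallyl aryl ether; C7 is the only ortho carbon carrying H (C8a is blocked), so allyl inversion places a normal prenyl group there, rearomatisation frees the 8-OH (3'-OH), and the neutral thermal conditions do not affect C2.

## Compound list
| No. | Name | SMILES | Role |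
|---|---|---|---|
| 1 | catechol | Oc1ccccc1O | starting material |
| 2 | 3-chloro-3-methylbut-1-yne | C#CC(C)(C)Cl | starting material |
| 3 | 2-[(2-methylbut-3-yn-2-yl)oxy]phenol | C#CC(C)(C)Oc1ccccc1O | intermediate |
| 4 | 2,2-dimethyl-2H-chromen-8-ol | CC1(C)C=Cc2cccc(O)c2O1 | intermediate |
| 5 | 6-Bpin-2,2-dimethyl-2H-chromen-8-ol | CC1(C)C=Cc2cc(B3OC(C)(C)C(C)(C)O3)cc(O)c2O1 | intermediate |
| 6 | 2-methylbut-3-en-2-ol | C=CC(C)(C)O | starting material |
| 7 | tert-butyl (2-methylbut-3-en-2-yl) carbonate | C=CC(C)(C)OC(=O)OC(C)(C)C | intermediate |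
| 8 | 6-Bpin-8-(1,1-dimethylallyloxy)-2,2-dimethyl-2H-chromene | CC1(C)C=Cc2cc(B3OC(C)(C)C(C)(C)O3)cc(OC(C)(C)C=C)c2O1 | intermediate |
| 9 | 7-hydroxy-4H-chromen-4-one | O=c1ccoc2cc(O)ccc12 | starting material |
| 10 | 7-(triisopropylsilyloxy)-4H-chromen-4-one | O=c1ccoc2cc(O[Si](C(C)C)(C(C)C)C(C)C)ccc12 | intermediate |
| 11 | (2S)-flavanone | CC1(C)C=Cc2cc([C@@H]3CC(=O)c4ccc(O[Si](C(C)C)(C(C)C)C(C)C)cc4O3)cc(OC(C)(C)C=C)c2O1 | intermediate |
| 12 | (2S,4S)-flavan-4-ol | CC1(C)C=Cc2cc([C@@H]3C[C@H](O)c4ccc(O[Si](C(C)C)(C(C)C)C(C)C)cc4O3)cc(OC(C)(C)C=C)c2O1 | intermediate |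
| 13 | (2S)-7-hydroxyflavan 3'-O-(1,1-dimethylallyl) ether | CC1(C)C=Cc2cc([C@@H]3CCc4ccc(O)cc4O3)cc(OC(C)(C)C=C)c2O1 | intermediate |
| 14 | kazinol B | CC(C)=CCc1c([C@@H]2CCc3ccc(O)cc3O2)cc2c(c1O)OC(C)(C)C=C2 | target |

## Summary
Total steps: 10.
Longest linear sequence: 8 (Steps 1, 2, 3, 5, 7, 8, 9, 10).

Three steps most likely to fail:

1. **Step 7.** The pinacol boronate may transmetalate slowly, the 7-silyloxychromone is a deactivated acceptor, and ee may erode.
   Fallback: move the stereocontrol to a different step. Make rac-11 with the more reactive achiral [Rh(OH)(cod)]2. Then resolve it by Noyori–Ikariya asymmetric transfer hydrogenation (Ru–TsDPEN, HCO2H/Et3N), which reduces only one flavanone enantiomer to the cis-flavan-4-ol. Carry forward whichever component is 2S, either 12 directly or recovered (S)-11 through Step 8.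

2. **Step 9.** Hydroxide may leave too slowly, or the quinone methide may tautomerise to the flav-3-ene.
   Fallback: switch from an ionic to a radical deoxygenation. Use Barton–McCombie on 12 (thiocarbonyldiimidazole, then (TMS)3SiH/AIBN, 80 °C), followed by TBAF, to reach 13. These conditions are neutral and tolerate the allyl aryl ether and the chromene.

3. **Step 3.** Ortho-borylation at C7 directed by OBpin, or reaction at the chromene alkene, could compete.
   Fallback: drop C–H borylation for a regiodefined halide route.
   - O-Alkylate 4-bromo-2-methoxyphenol with 2.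
   - Cyclise thermally to 6-bromo-8-methoxy-2,2-dimethylchromene.
   - Demethylate with EtSNa in DMF (SN2 is possible only at the methyl group) to give 6-bromo-2,2-dimethylchromen-8-ol.
   - Carry out the Step 5 etherification.
   - Treat with n-BuLi and B(OiPr)3 to give the boronic acid.

   This route also removes any Pd/Bpin cross-talk in Step 5 and supplies the more reactive boronic acid for Step 7.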